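The easy step comes first: 5 mol% of 12 mM puts 0.600 mM of free catalyst into the gamma flask, and the impurity charge of 0.15 mM is a quarter of that. These are the two amounts to hold against each other.

- gamma: starting material 12 mM; partner 0.95 equiv; free catalyst 5 mol%; impurity 0.15 mM; the very flask that is asked about, followed so far
- flask: starting material 12 mM; partner 0.950 equiv; free catalyst 5 mol%; impurity 0.15 mM

gamma run (percent of the starting material charged)

| time / h | product / % | starting material / % |
|---|---|---|
| 1.50 | 2.3 | 96.7 |
| 4.00 | 6.4 | 92.5 |
| 8.00 | 13.1 | 86.4 |
| 12.0 | 18.4 | 80.1 |
| 20.0 | 28.0 | 70.3 |
| 25.0 | 33.4 | 65.1 |
| 30.0 | 38.2 | 60.2 |

(readings scatter by 0.3 percentage points)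

- the analysis behind the earlier runs scatters by 0.3 percentage points, standard deviation
- no earlier run changes the charge of free catalyst; that part of a forecast is a guess
- no earlier run changes the charge of partner; that part of a forecast is a guess

- apparent order in free catalyst when 30% of the starting material are converted (percent change of the rate of making product for one percent more free catalyst charged)
- apparent order in partner when 30% of the starting material are converted (percent change of the rate of making product for one percent more partner charged)
- factor on the rate of making product when 30% of the starting material are converted if partner is charged twice over

The gamma readings reach 30% conversion near 20.0 h, but they share one catalyst charge, so they cannot show an order in it. You have to reckon that order from the charges, on a guess of your own. Guess that each impurity takes one free catalyst for good, early on, and freeze what remains: 0.450 mM of working catalyst. If the rate follows that amount, extra catalyst lands wholly on the working part. The order in free catalyst is then the poison factor, catalyst charged over catalyst left working: 1.33, so one percent more charged gives more than one percent more working. For the partner you hold no number of your own.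

The forecast set 1.1 for the order in catalyst, lower than your factor, with 0.5 for the order in partner and 1.45 for doubled partner, adding: “If it poisons catalyst, the order reaches about 1.33”. The gamma flask gives 1.3, 0.20 and 1.09.

    free catalyst + impurity → spent catalyst (k = 14000 L mol⁻¹ h⁻¹)
    starting material + free catalyst → catalyst intermediate A (k = 61.0 L mol⁻¹ h⁻¹)
    catalyst intermediate B ⇌ free catalyst + product (K = 0.0110 M, k = 3.20 h⁻¹)
    partner + catalyst intermediate A → catalyst intermediate B (k = 280 L mol⁻¹ h⁻¹)

In the gamma flask, spent catalyst holds 25.0% of the catalyst charged at 0.600 d, with impurity at 0%, so the subtraction behind the factor of 1.33 stands. Take away the step from free catalyst and impurity to spent catalyst, and the simulated run has order 1.0, not 1.3: with nothing subtracted, the factor is 1.00. That same run, without the step, gives 1.33 times the actual rate at 30% conversion, and the step is only a part of what holds that rate down.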